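**Retrosynthetic overview**

1. Target 17 comes from its bis-MOM ether 16; the prenyl group is carried from the second step, so no late C6/C8 prenylation is needed.
2. Ring C (the pyran) is closed last through the C4–C4a bond, by hydroboration and intramolecular B-alkyl Suzuki coupling of the aryl iodide/vinyl ether 14, not through the usual chalcone/flavanone or C2–O1 closure.
3. C2 is set one step earlier as an intermolecular C–O bond: iridium-catalysed asymmetric allylic etherification of iodophenol 8 with cinnamyl carbonate 12.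
4. Iodophenol 8 comes from resorcinol 1 (bis-MOM, lithiation/prenylation, steric C–H borylation/oxidation, iodination). Phenol 7 is mirror-symmetric, so the 6-prenyl pattern is fixed by symmetry. Carbonate 12 comes from 3,5-dimethoxycinnamic acid 9.
5. Ring order: rings A and B are bought as benzenes; ring C is the only ring formed.

Assumption: the (Ra,Rc,Rc)-phosphoramidite is taken to give the (R)-ether in step 7, by analogy with the parent cinnamyl carbonate/aryloxide reaction. This is from memory and is checked on the first run by chiral HPLC; if the antipode forms, the (Sa,Sc,Sc) ligand is used with nothing else changed.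

**Route**

Step 1
Reactants: 1 resorcinol (benzene-1,3-diol)
Product: 2 1,3-bis(methoxymethoxy)benzene
Conditions: MOMCl (2.5 equiv), i-Pr2NEt (3 equiv), CH2Cl2, 0 °C to rt
Reagents that add atoms: chloromethyl methyl ether (MOMCl), COCCl
Why: Double O-alkylation of the phenols (Williamson-type acetal formation) installs the MOM groups, which direct the lithiation in step 2 and come off under mild acid at the end.

Step 2
Reactants: 2 1,3-bis(methoxymethoxy)benzene
Product: 5 1,3-bis(methoxymethoxy)-2-(3-methylbut-2-en-1-yl)benzene, via aryllithium 3 (not isolated), via arylcopper 4 (not isolated)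
Conditions: n-BuLi (1.1 equiv), THF, 0 °C to rt; CuBr·SMe2 (1.0 equiv), −40 °C; prenyl bromide (1.2 equiv), −78 °C to rt
Reagents that add atoms: prenyl bromide (1-bromo-3-methylbut-2-ene), CC(C)=CCBr
Why: Directed ortho-metalation occurs at the carbon flanked by both OMOM groups, and the arylcopper alkylates prenyl bromide at its primary carbon (SN2), giving the linear prenyl group.

Step 3
Reactants: 5 1,3-bis(methoxymethoxy)-2-(3-methylbut-2-en-1-yl)benzene
Product: 7 3,5-bis(methoxymethoxy)-4-(3-methylbut-2-en-1-yl)phenol, via arylboronate 6 (not isolated)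
Conditions: [Ir(OMe)(cod)]2 (1.5 mol %), 4,4'-di-tert-butyl-2,2'-bipyridine (3 mol %), B2pin2 (1.0 equiv), THF, 60 °C; then 30% H2O2, aq NaOH, 0 °C
Reagents that add atoms: hydrogen peroxide, OO
Why: Sterically governed iridium-catalysed aromatic C–H borylation (Ishiyama–Miyaura–Hartwig) goes to the only ring C–H with no ortho substituent, para to the prenyl group, and boronate oxidation then gives a mirror-symmetric phenol; H2O2/NaOH leaves the trisubstituted alkene alone.

Step 4
Reactants: 7 3,5-bis(methoxymethoxy)-4-(3-methylbut-2-en-1-yl)phenol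
Product: 8 2-iodo-3,5-bis(methoxymethoxy)-4-(3-methylbut-2-en-1-yl)phenol
Conditions: I2 (1.0 equiv, slow addition), NaHCO3 (1.5 equiv), THF/H2O, 0 °C
Reagents that add atoms: iodine, II
Why: Electrophilic aromatic iodination ortho to the free phenol can give only one mono-iodide because the two open ring positions are equivalent, and the phenol ring reacts far faster than the prenyl alkene whose neighbouring oxygens are both capped.

Step 5
Reactants: 9 (E)-3-(3,5-dimethoxyphenyl)prop-2-enoic acid (3,5-dimethoxycinnamic acid)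
Product: 11 (E)-3-(3,5-dimethoxyphenyl)prop-2-en-1-ol, via mixed anhydride 10 (not isolated)
Conditions: i-BuOCOCl, N-methylmorpholine, THF, −15 °C; then NaBH4, H2O, 0 °C
Reagents that add atoms: none
Why: Mixed carbonic anhydride activation followed by borohydride reduction gives the allylic alcohol by 1,2-reduction without touching the conjugated alkene.

Step 6
Reactants: 11 (E)-3-(3,5-dimethoxyphenyl)prop-2-en-1-ol
Product: 12 (E)-3-(3,5-dimethoxyphenyl)prop-2-en-1-yl methyl carbonate
Conditions: ClCO2Me (1.3 equiv), pyridine (2 equiv), CH2Cl2, 0 °C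
Reagents that add atoms: methyl chloroformate, COC(Cl)=O
Why: O-acylation of the primary allylic alcohol gives the linear carbonate, the standard electrophile for iridium allylic substitution.

Step 7
Reactants: 8 2-iodo-3,5-bis(methoxymethoxy)-4-(3-methylbut-2-en-1-yl)phenol; 12 (E)-3-(3,5-dimethoxyphenyl)prop-2-en-1-yl methyl carbonate
Product: 14 1-{[(1R)-1-(3,5-dimethoxyphenyl)prop-2-en-1-yl]oxy}-2-iodo-3,5-bis(methoxymethoxy)-4-(3-methylbut-2-en-1-yl)benzene, via lithium aryloxide 13 (not isolated)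
Conditions: 8, LiN(SiMe3)2 (1.0 equiv), THF, 0 °C; then 12 (1.3 equiv), [Ir(cod)Cl]2 (2 mol %), (Ra,Rc,Rc)-O,O'-(1,1'-binaphthyl-2,2'-diyl)-N,N-bis(1-phenylethyl)phosphoramidite (4 mol %, catalyst pre-activated with n-PrNH2), THF, rt
Reagents that add atoms: none
Why: Iridium-catalysed asymmetric allylic etherification (Hartwig–Helmchen type): the cyclometalated iridium–phosphoramidite forms a π-allyl complex from 12, the lithium aryloxide attacks the aryl-bearing terminus to give the branched ether, and the ligand controls the face so that C2 is formed directly as (R); lithium in THF favours O- over C-attack and the aryl iodide is inert to monovalent iridium.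

Step 8
Reactants: 14 1-{[(1R)-1-(3,5-dimethoxyphenyl)prop-2-en-1-yl]oxy}-2-iodo-3,5-bis(methoxymethoxy)-4-(3-methylbut-2-en-1-yl)benzene
Product: 16 (2R)-2-(3,5-dimethoxyphenyl)-5,7-bis(methoxymethoxy)-6-(3-methylbut-2-en-1-yl)chromane, via alkylborane 15 (not isolated)
Conditions: 9-BBN (1.2 equiv), THF, 0 °C to rt; then PdCl2(dppf) (5 mol %), 3 M aq NaOH (3 equiv), THF, 65 °C
Reagents that add atoms: none
Why: 9-BBN hydroborates the monosubstituted vinyl group anti-Markovnikov and ignores the much slower trisubstituted prenyl alkene, and the B-alkyl borane then closes ring C by intramolecular B-alkyl Suzuki–Miyaura coupling (zerovalent palladium inserts into the C–I bond); no bond to C2 is touched, so the (R) centre is carried through.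

Step 9
Reactants: 16 (2R)-2-(3,5-dimethoxyphenyl)-5,7-bis(methoxymethoxy)-6-(3-methylbut-2-en-1-yl)chromane
Product: 17 (2R)-2-(3,5-dimethoxyphenyl)-6-(3-methylbut-2-en-1-yl)chromane-5,7-diol (CNP0147692.1)
Conditions: 3 M HCl, MeOH, rt
Reagents that add atoms: none
Why: Acid-catalysed methanolysis of the two MOM acetals frees the phenols; the C2–O bond does not ionise because the 3,5-dimethoxyphenyl ring (both OMe meta) gives no benzylic cation stabilisation, so C2 stays (R), and at room temperature the prenyl group does not cyclise onto the new phenols.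

**Compound list**

1 | resorcinol (benzene-1,3-diol) | Oc1cccc(O)c1 | starting material
2 | 1,3-bis(methoxymethoxy)benzene | COCOc1cccc(OCOC)c1 | intermediate
3 | [2,6-bis(methoxymethoxy)phenyl]lithium | [Li]c1c(OCOC)cccc1OCOC | intermediate
4 | [2,6-bis(methoxymethoxy)phenyl]copper | [Cu]c1c(OCOC)cccc1OCOC | intermediate
5 | 1,3-bis(methoxymethoxy)-2-(3-methylbut-2-en-1-yl)benzene | COCOc1cccc(OCOC)c1CC=C(C)C | intermediate
6 | 2-[3,5-bis(methoxymethoxy)-4-(3-methylbut-2-en-1-yl)phenyl]-4,4,5,5-tetramethyl-1,3,2-dioxaborolane | COCOc1cc(B2OC(C)(C)C(C)(C)O2)cc(OCOC)c1CC=C(C)C | intermediate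
7 | 3,5-bis(methoxymethoxy)-4-(3-methylbut-2-en-1-yl)phenol | COCOc1cc(O)cc(OCOC)c1CC=C(C)C | intermediate
8 | 2-iodo-3,5-bis(methoxymethoxy)-4-(3-methylbut-2-en-1-yl)phenol | COCOc1cc(O)c(I)c(OCOC)c1CC=C(C)C | intermediate
9 | (E)-3-(3,5-dimethoxyphenyl)prop-2-enoic acid | COc1cc(OC)cc(/C=C/C(=O)O)c1 | starting material
10 | (E)-3-(3,5-dimethoxyphenyl)prop-2-enoic isobutyl carbonic anhydride | COc1cc(OC)cc(/C=C/C(=O)OC(=O)OCC(C)C)c1 | intermediate
11 | (E)-3-(3,5-dimethoxyphenyl)prop-2-en-1-ol | COc1cc(OC)cc(/C=C/CO)c1 | intermediate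
12 | (E)-3-(3,5-dimethoxyphenyl)prop-2-en-1-yl methyl carbonate | COC(=O)OC/C=C/c1cc(OC)cc(OC)c1 | intermediate
13 | lithium 2-iodo-3,5-bis(methoxymethoxy)-4-(3-methylbut-2-en-1-yl)phenolate | [Li+].[O-]c1cc(OCOC)c(CC=C(C)C)c(OCOC)c1I | intermediate
14 | 1-{[(1R)-1-(3,5-dimethoxyphenyl)prop-2-en-1-yl]oxy}-2-iodo-3,5-bis(methoxymethoxy)-4-(3-methylbut-2-en-1-yl)benzene | C=C[C@@H](Oc1cc(OCOC)c(CC=C(C)C)c(OCOC)c1I)c1cc(OC)cc(OC)c1 | intermediate
15 | 9-{(3R)-3-(3,5-dimethoxyphenyl)-3-[2-iodo-3,5-bis(methoxymethoxy)-4-(3-methylbut-2-en-1-yl)phenoxy]propyl}-9-borabicyclo[3.3.1]nonane | C1CC2CCCC(C1)B2CC[C@@H](Oc1cc(OCOC)c(CC=C(C)C)c(OCOC)c1I)c1cc(OC)cc(OC)c1 | intermediate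
16 | (2R)-2-(3,5-dimethoxyphenyl)-5,7-bis(methoxymethoxy)-6-(3-methylbut-2-en-1-yl)chromane | COc1cc(OC)cc([C@H]2CCc3c(cc(OCOC)c(CC=C(C)C)c3OCOC)O2)c1 | intermediate
17 | (2R)-2-(3,5-dimethoxyphenyl)-6-(3-methylbut-2-en-1-yl)chromane-5,7-diol | COc1cc(OC)cc([C@H]2CCc3c(cc(O)c(CC=C(C)C)c3O)O2)c1 | target

**Step count and risk**

Total steps: 9 (seven in the main line, two for the carbonate). Longest linear sequence: 7 (steps 1, 2, 3, 4, 7, 8, 9).

The three steps most likely to fail:

Step 3 (C–H borylation with the prenyl alkene present). The HBpin by-product or the iridium boryl species may attack the alkene. The fallback removes the alkene from this step by reversing the order; it sets out from 2 and comes back at 7.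
- The same iridium/B2pin2 system borylates 2 at its one unhindered C–H and gives 2-[3,5-bis(methoxymethoxy)phenyl]-4,4,5,5-tetramethyl-1,3,2-dioxaborolane F1.
- H2O2/NaOH oxidises this to 3,5-bis(methoxymethoxy)phenol F2.
- i-Pr3SiCl/imidazole in DMF gives [3,5-bis(methoxymethoxy)phenoxy]tri(propan-2-yl)silane F3. Its bulky, non-coordinating silyl ether leaves the carbon between the two OMOM groups as the only site for directed lithiation.
- n-BuLi in THF at 0 °C gives [2,6-bis(methoxymethoxy)-4-(triisopropylsilyloxy)phenyl]lithium F4, and CuBr·SMe2 gives [2,6-bis(methoxymethoxy)-4-(triisopropylsilyloxy)phenyl]copper F5.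
- Prenyl bromide gives [3,5-bis(methoxymethoxy)-4-(3-methylbut-2-en-1-yl)phenoxy]tri(propan-2-yl)silane F6, and n-Bu4NF removes silicon to give 7.

Step 7 (asymmetric allylic etherification). The hindered, very electron-rich ortho-iodo aryloxide may C-allylate at its free ortho carbon, react slowly, or give modest ee. The fallback makes the C4–C4a bond first and the C2–O bond last with inversion; it sets out from 12 and 8 and comes back at 16.
- The same iridium catalysis with the (Sa,Sc,Sc) ligand and the unhindered hydroxide surrogate KOSiEt3 converts 12 into {[(1S)-1-(3,5-dimethoxyphenyl)prop-2-en-1-yl]oxy}triethylsilane F7.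
- 9-BBN gives 9-[(3S)-3-(3,5-dimethoxyphenyl)-3-(triethylsilyloxy)propyl]-9-borabicyclo[3.3.1]nonane F8.
- Intermolecular B-alkyl Suzuki coupling with 8 (PdCl2(dppf), aq NaOH, THF) gives 2-[(3S)-3-(3,5-dimethoxyphenyl)-3-(triethylsilyloxy)propyl]-3,5-bis(methoxymethoxy)-4-(3-methylbut-2-en-1-yl)phenol F9.
- n-Bu4NF gives 2-[(3S)-3-(3,5-dimethoxyphenyl)-3-hydroxypropyl]-3,5-bis(methoxymethoxy)-4-(3-methylbut-2-en-1-yl)phenol F10.
- Intramolecular Mitsunobu etherification (PPh3, DIAD, THF, 0 °C) closes ring C with inversion, (S) to (R), giving 16.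

Step 8 (hydroboration/intramolecular Suzuki). The doubly ortho-oxygenated aryl iodide may undergo protodeiodination, or the alkyl transfer to palladium may be slow. The fallback closes the ring by an anionic route without palladium; it sets out from 14 and comes back at 16.
- 9-BBN gives 15 as before, and NaOH/H2O2 oxidises it to (3R)-3-(3,5-dimethoxyphenyl)-3-[2-iodo-3,5-bis(methoxymethoxy)-4-(3-methylbut-2-en-1-yl)phenoxy]propan-1-ol F11.
- CBr4/PPh3 gives 1-{[(1R)-3-bromo-1-(3,5-dimethoxyphenyl)propyl]oxy}-2-iodo-3,5-bis(methoxymethoxy)-4-(3-methylbut-2-en-1-yl)benzene F12.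
- n-BuLi in THF at −78 °C exchanges the aryl iodide faster than it touches the primary bromide and gives (2-{[(1R)-3-bromo-1-(3,5-dimethoxyphenyl)propyl]oxy}-4,6-bis(methoxymethoxy)-5-(3-methylbut-2-en-1-yl)phenyl)lithium F13.
- On warming, the aryllithium displaces the bromide (Parham cyclialkylation) and gives 16 with C2 untouched.

**Further compounds**

F1 | step 3 | 2-[3,5-bis(methoxymethoxy)phenyl]-4,4,5,5-tetramethyl-1,3,2-dioxaborolane | COCOc1cc(OCOC)cc(B2OC(C)(C)C(C)(C)O2)c1
F2 | step 3 | 3,5-bis(methoxymethoxy)phenol | COCOc1cc(O)cc(OCOC)c1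
F3 | step 3 | [3,5-bis(methoxymethoxy)phenoxy]tri(propan-2-yl)silane | COCOc1cc(OCOC)cc(O[Si](C(C)C)(C(C)C)C(C)C)c1
F4 | step 3 | [2,6-bis(methoxymethoxy)-4-(triisopropylsilyloxy)phenyl]lithium | [Li]c1c(OCOC)cc(O[Si](C(C)C)(C(C)C)C(C)C)cc1OCOC
F5 | step 3 | [2,6-bis(methoxymethoxy)-4-(triisopropylsilyloxy)phenyl]copper | [Cu]c1c(OCOC)cc(O[Si](C(C)C)(C(C)C)C(C)C)cc1OCOC
F6 | step 3 | [3,5-bis(methoxymethoxy)-4-(3-methylbut-2-en-1-yl)phenoxy]tri(propan-2-yl)silane | COCOc1cc(O[Si](C(C)C)(C(C)C)C(C)C)cc(OCOC)c1CC=C(C)C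
F7 | step 7 | {[(1S)-1-(3,5-dimethoxyphenyl)prop-2-en-1-yl]oxy}triethylsilane | C=C[C@H](O[Si](CC)(CC)CC)c1cc(OC)cc(OC)c1
F8 | step 7 | 9-[(3S)-3-(3,5-dimethoxyphenyl)-3-(triethylsilyloxy)propyl]-9-borabicyclo[3.3.1]nonane | C1CC2CCCC(C1)B2CC[C@H](O[Si](CC)(CC)CC)c1cc(OC)cc(OC)c1
F9 | step 7 | 2-[(3S)-3-(3,5-dimethoxyphenyl)-3-(triethylsilyloxy)propyl]-3,5-bis(methoxymethoxy)-4-(3-methylbut-2-en-1-yl)phenol | COCOc1cc(O)c(CC[C@H](O[Si](CC)(CC)CC)c2cc(OC)cc(OC)c2)c(OCOC)c1CC=C(C)C
F10 | step 7 | 2-[(3S)-3-(3,5-dimethoxyphenyl)-3-hydroxypropyl]-3,5-bis(methoxymethoxy)-4-(3-methylbut-2-en-1-yl)phenol | COCOc1cc(O)c(CC[C@H](O)c2cc(OC)cc(OC)c2)c(OCOC)c1CC=C(C)C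
F11 | step 8 | (3R)-3-(3,5-dimethoxyphenyl)-3-[2-iodo-3,5-bis(methoxymethoxy)-4-(3-methylbut-2-en-1-yl)phenoxy]propan-1-ol | OCC[C@@H](Oc1cc(OCOC)c(CC=C(C)C)c(OCOC)c1I)c1cc(OC)cc(OC)c1
F12 | step 8 | 1-{[(1R)-3-bromo-1-(3,5-dimethoxyphenyl)propyl]oxy}-2-iodo-3,5-bis(methoxymethoxy)-4-(3-methylbut-2-en-1-yl)benzene | BrCC[C@@H](Oc1cc(OCOC)c(CC=C(C)C)c(OCOC)c1I)c1cc(OC)cc(OC)c1
F13 | step 8 | (2-{[(1R)-3-bromo-1-(3,5-dimethoxyphenyl)propyl]oxy}-4,6-bis(methoxymethoxy)-5-(3-methylbut-2-en-1-yl)phenyl)lithium | BrCC[C@@H](Oc1cc(OCOC)c(CC=C(C)C)c(OCOC)c1[Li])c1cc(OC)cc(OC)c1
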